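**Strategy.** Everything rests on closing the γ-lactone (ring O–C6–C7–C11–C12) through its alkyl C6–O bond. C6 is a secondary allylic carbon γ to the C12 carboxyl, so the 6,7-syn seco acid that an indium Barbier coupling with acrolein should deliver is the right precursor. Mitsunobu lactonisation closes the ring by carboxylate SN2 attack and, in the same operation, inverts C6 to give the trans-fused 12,6-olide. The precursor is an acyclic 4-hydroxy-2-methylidenehex-5-enoic acid carrying the L-threitol-derived C8/C9 acetonide and the C1=C10 enoate tail. Ring-closing metathesis of its C6 vinyl group onto the C4 isopropenyl group then forms the cis,cis-cyclodecadiene.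

Key step: step 11

Remark: germacrane numbering is used (C6 bears the lactone oxygen, C11=C13 is the exo-methylene, C12 the lactone carbonyl, C14 the carboxyl on C10, C15 the methyl on C4); the target is (6R,7S,8S,9S), 1(10)E, 4Z, and the (4S,5S) centres of 1 map onto C9 and C8.

Step 1
Reactants: 1 (+)-2,3-O-isopropylidene-L-threitol
Product: 2 mono-TBS ether of 1
Conditions: NaH (1.0 equiv), THF, 0 °C; then TBSCl (1.0 equiv), rt
Reagents that add atoms: tert-butyl(chloro)dimethylsilane, CC(C)(C)[Si](C)(C)Cl
Why: One equivalent of NaH gives the monoalkoxide of the C2-symmetric diol, which is silylated once (Williamson-type O-silylation, monoprotection of a symmetric diol); the two dioxolane centres are untouched.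

Step 2
Reactants: 2 mono-TBS ether
Product: 3 aldehyde (future C10)
Conditions: Dess–Martin periodinane, CH2Cl2, 0 °C → rt
Reagents that add atoms: none
Why: Dess–Martin oxidation converts the free primary alcohol into the aldehyde under neutral, non-epimerising conditions.

Step 3
Reactants: 3 aldehyde
Product: 4 terminal alkyne
Conditions: dimethyl (1-diazo-2-oxopropyl)phosphonate, K2CO3, MeOH, 0 °C → rt
Reagents that add atoms: Ohira–Bestmann reagent, CC(=O)C(=[N+]=[N-])P(=O)(OC)OC
Why: Seyferth–Gilbert homologation with the Ohira–Bestmann reagent turns the aldehyde into the terminal alkyne; the trans-dioxolane is the stable epimer, so the α-centre should not be scrambled by K2CO3/MeOH.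

Step 4
Reactants: 4 terminal alkyne
Product: 5 2-(trimethylsilyl)ethyl (TMSE) acrylate
Conditions: Pd(OAc)2 (2 mol %), 2-(diphenylphosphino)pyridine, MsOH (cat.), CO (20 bar), Me3SiCH2CH2OH (3 equiv), toluene, 50 °C
Reagents that add atoms: carbon monoxide, [C-]#[O+]; 2-(trimethylsilyl)ethanol, C[Si](C)(C)CCO
Why: Palladium-hydride-catalysed Markovnikov hydroalkoxycarbonylation of the terminal alkyne places the ester carbon (C14) on the internal carbon (C10) and gives the 2-substituted acrylate; the pyridylphosphine buffers the acid so that the TBS ether and acetonide should survive.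

Step 5
Reactants: 5 TMSE acrylate; 6 2-methylhexa-1,5-diene
Product: 7 (E)-trisubstituted enoate (C1=C10 in place, C4 isopropenyl tail)
Conditions: 6 (5 equiv), second-generation Hoveyda–Grubbs catalyst (5 mol %), toluene, 60 °C, argon sweep
Reagents that add atoms: none
Why: Olefin cross-metathesis between the 1,1-disubstituted acrylate and the monosubstituted end of the diene (the isopropenyl end is too hindered to react) should give the trisubstituted enoate under thermodynamic control with C2 trans to the ester, which is the (E) geometry that becomes the ring-cis C1=C10 bond.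

Step 6
Reactants: 7 enoate TBS ether
Product: 8 primary alcohol
Conditions: HF·pyridine, pyridine, THF, 0 °C → rt
Reagents that add atoms: none
Why: Silyl ether cleavage with buffered HF·pyridine removes the primary TBS group, while the TMSE ester (which needs naked fluoride) and the acetonide are kept.

Step 7
Reactants: 8 primary alcohol
Product: 9 aldehyde (C7)
Conditions: Dess–Martin periodinane, CH2Cl2, 0 °C → rt
Reagents that add atoms: none
Why: Dess–Martin oxidation gives the α-alkoxy aldehyde without epimerising the adjacent dioxolane centre, whose trans arrangement is in any case the stable one.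

Step 8
Reactants: 9 aldehyde; 10 methyl acrylate
Product: 11 Morita–Baylis–Hillman adduct (both carbinol epimers)
Conditions: 10 (10 equiv), DABCO (1 equiv), 1,4-dioxane/H2O (1:1), rt
Reagents that add atoms: none
Why: Morita–Baylis–Hillman reaction: the DABCO–acrylate enolate attacks the reactive α-alkoxy aldehyde and attaches C11, C12 and C13; the new carbinol centre need not be controlled because it becomes sp2 in step 9, and the hindered trisubstituted enoate is inert.

Step 9
Reactants: 11 Morita–Baylis–Hillman adduct
Product: 12 (Z)-2-(bromomethyl)enoate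
Conditions: NBS, Me2S, CH2Cl2, 0 °C; then 11, 0 °C → rt
Reagents that add atoms: N-bromosuccinimide, O=C1CCC(=O)N1Br
Why: The bromodimethylsulfonium reagent activates the hydroxyl and bromide attacks the methylene terminus (SN2′, Corey–Kim-type allylic bromination with transposition), giving the thermodynamically preferred (Z)-bromide in which CH2Br is cis to C8.

Step 10
Reactants: 12 allylic bromide; 13 acrolein
Product: 15 (6S,7S)-seco hydroxy acid, via seco hydroxy methyl ester 14 (not isolated)
Conditions: In powder (1.5 equiv), 13 (2 equiv), THF/H2O (1:1), rt; volatiles removed; then LiOH·H2O (3 equiv), THF/H2O, 0 °C; cold 0.5 M HCl to pH 4, product used at once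
Reagents that add atoms: lithium hydroxide, [Li+].[OH-]
Why: Indium-mediated Barbier allylation: the allylindium reacts at its γ-carbon (C7) through a six-membered chair with CH2In cis to C8, which should give the 6,7-syn adduct, while C8–H eclipses the C7=C11 bond to avoid A(1,3) strain and the aldehyde adds to the C7 face anti to C9 (the larger, better σ-donating substituent of C8), setting (6S,7S); LiOH then hydrolyses only the methyl ester, whose cleavage is assisted by the γ-hydroxyl, while the hindered TMSE enoate survives.

Step 11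
Reactants: 15 seco hydroxy acid
Product: 16 trans-α-methylene-γ-butyrolactone with a C6 vinyl group
Conditions: PPh3 (1.5 equiv), DIAD (1.5 equiv), THF (0.02 M), −20 °C → rt
Reagents that add atoms: none
Why: PPh3 and DIAD form the betaine, which is protonated by the carboxylic acid and converts the C6 hydroxyl into an alkoxyphosphonium leaving group; the C12 carboxylate oxygen then displaces Ph3P=O at C6 in an intramolecular SN2 reaction, forming the O–C6 bond. The closest known reaction type is the Mitsunobu lactonisation of γ-hydroxy acids with inversion. The five-membered lactone closes in the 5-exo-tet mode. The only stereocentre changed is C6, whose (6R) configuration follows from stereospecific backside attack on the (6S) carbinol, so the trans 6,7-relationship derives from the syn relationship set in step 10. The step needs O-alkylation at C6 in preference to SN2′ attack at the vinyl terminus (a seven-membered ring) and to closure through an acyloxyphosphonium with retention; the five-ring geometry, the unhindered vinyl carbinol and betaine formation at low temperature should secure this. The TMSE ester, the acetonide and the other alkenes are inert.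

Step 12
Reactants: 16 vinyl lactone
Product: 17 ten-membered carbocycle (acetonide, TMSE ester)
Conditions: second-generation Hoveyda–Grubbs catalyst (15 mol %), 1,4-benzoquinone (cat.), toluene (0.5 mM), 100 °C
Reagents that add atoms: none
Why: Ring-closing metathesis: the catalyst loads on the monosubstituted C6 vinyl group and closes onto the C4 isopropenyl group with loss of ethene; the ten-membered ring should form with the ring-cis (Z) C4=C5 bond, and neither the lactone exo-methylene (only a four-membered ring possible) nor the trisubstituted enoate offers a competitive closure.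

Step 13
Reactants: 17 macrocyclic acetonide
Product: 18 8,9-diol
Conditions: AcOH/H2O (4:1), 40 °C
Reagents that add atoms: none
Why: Acid-catalysed acetal hydrolysis releases the diol; the lactone, the TMSE ester and the alkenes tolerate warm aqueous acetic acid, and the diol is used at once to limit translactonisation to the 8-hydroxyl.

Step 14
Reactants: 18 diol; 19 angelic acid
Product: 20 8,9-diangelate TMSE ester
Conditions: 19 (6 equiv), 2,4,6-trichlorobenzoyl chloride, Et3N, toluene, rt; then 18, toluene, 80 °C
Reagents that add atoms: none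
Why: Yamaguchi-type esterification through the preformed angelic 2,4,6-trichlorobenzoic mixed anhydride, run without a nucleophilic catalyst, should acylate both secondary hydroxyls without isomerising the (Z)-2-methylbut-2-enoyl groups to tiglates.

Step 15
Reactants: 20 diangelate TMSE ester
Product: 21 target acid
Conditions: tris(dimethylamino)sulfonium difluorotrimethylsilicate (TASF, 3 equiv), DMF, 0 °C → rt; cold 0.5 M HCl work-up
Reagents that add atoms: none
Why: Fluoride attacks silicon and triggers β-elimination of the 2-(trimethylsilyl)ethyl ester (ethene and Me3SiF leave), freeing the C14 acid under non-hydrolytic conditions that should spare the lactone and both angelates.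

**Compound list**

1 | (4S,5S)-2,2-dimethyl-1,3-dioxolane-4,5-dimethanol ((+)-2,3-O-isopropylidene-L-threitol) | OC[C@@H]1OC(C)(C)O[C@H]1CO | starting material
2 | [(4S,5S)-5-({[tert-butyl(dimethyl)silyl]oxy}methyl)-2,2-dimethyl-1,3-dioxolan-4-yl]methanol | OC[C@@H]1OC(C)(C)O[C@H]1CO[Si](C)(C)C(C)(C)C | intermediate
3 | (4R,5S)-5-({[tert-butyl(dimethyl)silyl]oxy}methyl)-2,2-dimethyl-1,3-dioxolane-4-carbaldehyde | O=C[C@@H]1OC(C)(C)O[C@H]1CO[Si](C)(C)C(C)(C)C | intermediate
4 | tert-butyl{[(4S,5S)-5-ethynyl-2,2-dimethyl-1,3-dioxolan-4-yl]methoxy}dimethylsilane | C#C[C@@H]1OC(C)(C)O[C@H]1CO[Si](C)(C)C(C)(C)C | intermediate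
5 | 2-(trimethylsilyl)ethyl 2-[(4S,5S)-5-({[tert-butyl(dimethyl)silyl]oxy}methyl)-2,2-dimethyl-1,3-dioxolan-4-yl]prop-2-enoate | C=C(C(=O)OCC[Si](C)(C)C)[C@@H]1OC(C)(C)O[C@H]1CO[Si](C)(C)C(C)(C)C | intermediate
6 | 2-methylhexa-1,5-diene | C=C(C)CCC=C | starting material
7 | 2-(trimethylsilyl)ethyl (2E)-2-[(4S,5S)-5-({[tert-butyl(dimethyl)silyl]oxy}methyl)-2,2-dimethyl-1,3-dioxolan-4-yl]-6-methylhepta-2,6-dienoate | C=C(C)CC/C=C(/C(=O)OCC[Si](C)(C)C)[C@@H]1OC(C)(C)O[C@H]1CO[Si](C)(C)C(C)(C)C | intermediate
8 | 2-(trimethylsilyl)ethyl (2E)-2-[(4S,5S)-5-(hydroxymethyl)-2,2-dimethyl-1,3-dioxolan-4-yl]-6-methylhepta-2,6-dienoate | C=C(C)CC/C=C(/C(=O)OCC[Si](C)(C)C)[C@@H]1OC(C)(C)O[C@H]1CO | intermediate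
9 | 2-(trimethylsilyl)ethyl (2E)-2-[(4S,5R)-5-formyl-2,2-dimethyl-1,3-dioxolan-4-yl]-6-methylhepta-2,6-dienoate | C=C(C)CC/C=C(/C(=O)OCC[Si](C)(C)C)[C@@H]1OC(C)(C)O[C@H]1C=O | intermediate
10 | methyl prop-2-enoate (methyl acrylate) | C=CC(=O)OC | starting material
11 | 2-(trimethylsilyl)ethyl (2E)-2-{(4S,5S)-5-[1-hydroxy-2-(methoxycarbonyl)prop-2-en-1-yl]-2,2-dimethyl-1,3-dioxolan-4-yl}-6-methylhepta-2,6-dienoate (both carbinol epimers) | C=C(C)CC/C=C(/C(=O)OCC[Si](C)(C)C)[C@@H]1OC(C)(C)O[C@H]1C(O)C(=C)C(=O)OC | intermediate
12 | 2-(trimethylsilyl)ethyl (2E)-2-{(4S,5S)-5-[(1Z)-3-bromo-2-(methoxycarbonyl)prop-1-en-1-yl]-2,2-dimethyl-1,3-dioxolan-4-yl}-6-methylhepta-2,6-dienoate | C=C(C)CC/C=C(/C(=O)OCC[Si](C)(C)C)[C@@H]1OC(C)(C)O[C@H]1/C=C(\CBr)C(=O)OC | intermediate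
13 | prop-2-enal (acrolein) | C=CC=O | starting material
14 | 2-(trimethylsilyl)ethyl (2E)-2-{(4S,5S)-5-[(3S,4S)-4-hydroxy-2-(methoxycarbonyl)hexa-1,5-dien-3-yl]-2,2-dimethyl-1,3-dioxolan-4-yl}-6-methylhepta-2,6-dienoate (seco hydroxy methyl ester, 6S,7S,8S,9S) | COC(=O)C(=C)[C@@H]([C@@H](O)C=C)[C@@H]1OC(C)(C)O[C@H]1/C(C(=O)OCC[Si](C)(C)C)=C\CCC(C)=C | intermediate (not isolated)
15 | (3S,4S)-4-hydroxy-2-methylidene-3-[(4S,5S)-2,2-dimethyl-5-{(2E)-6-methyl-1-oxo-1-[2-(trimethylsilyl)ethoxy]hepta-2,6-dien-2-yl}-1,3-dioxolan-4-yl]hex-5-enoic acid (seco hydroxy acid) | OC(=O)C(=C)[C@@H]([C@@H](O)C=C)[C@@H]1OC(C)(C)O[C@H]1/C(C(=O)OCC[Si](C)(C)C)=C\CCC(C)=C | intermediate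
16 | 2-(trimethylsilyl)ethyl (2E)-2-{(4S,5S)-5-[(2R,3S)-2-ethenyl-4-methylidene-5-oxooxolan-3-yl]-2,2-dimethyl-1,3-dioxolan-4-yl}-6-methylhepta-2,6-dienoate (trans-lactone, 6R,7S) | C=C1C(=O)O[C@H](C=C)[C@H]1[C@@H]2OC(C)(C)O[C@H]2/C(C(=O)OCC[Si](C)(C)C)=C\CCC(C)=C | intermediate
17 | 2-(trimethylsilyl)ethyl (6R,7S,8S,9S,1(10)E,4Z)-8,9-(isopropylidenedioxy)-12-oxo-6,12-epoxygermacra-1(10),4,11(13)-trien-14-oate (12,6-olide, 8,9-acetonide) | C=C1C(=O)O[C@@H]2/C=C(/C)CC/C=C(/C(=O)OCC[Si](C)(C)C)[C@@H]3OC(C)(C)O[C@H]3[C@@H]12 | intermediate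
18 | 2-(trimethylsilyl)ethyl ester of the (6R,7R,8S,9S)-8,9-dihydroxy-12,6-olide (diol of 17) | C=C1C(=O)O[C@@H]2/C=C(/C)CC/C=C(/C(=O)OCC[Si](C)(C)C)[C@H](O)[C@@H](O)[C@@H]12 | intermediate
19 | (2Z)-2-methylbut-2-enoic acid (angelic acid) | C/C=C(/C)C(=O)O | starting material
20 | 2-(trimethylsilyl)ethyl ester of the (6R,7S,8S,9S)-8,9-bis(angeloyloxy)-12,6-olide | C=C1C(=O)O[C@@H]2/C=C(/C)CC/C=C(/C(=O)OCC[Si](C)(C)C)[C@H](OC(=O)/C(C)=C\C)[C@@H](OC(=O)/C(C)=C\C)[C@@H]12 | intermediate
21 | (6R,7S,8S,9S,1(10)E,4Z)-8,9-bis{[(2Z)-2-methylbut-2-enoyl]oxy}-12-oxo-6,12-epoxygermacra-1(10),4,11(13)-trien-14-oic acid (CNP0154468.1) | C=C1C(=O)O[C@@H]2/C=C(/C)CC/C=C(/C(=O)O)[C@H](OC(=O)/C(C)=C\C)[C@@H](OC(=O)/C(C)=C\C)[C@@H]12 | target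

**Step count.** Total: 15 steps. Longest linear sequence: 15 steps (fully linear from 1; 6, 10, 13 and 19 enter as purchased reagents).

**Steps most likely to fail**

Step 12 (ring-closing metathesis). The ten-membered ring may close too slowly because the trans-lactone holds the two chain ends apart. Intermolecular metathesis through the vinyl group, or attack on the trisubstituted enoate with loss of the tail, could then take over. The fallback closes the macrocycle before the lactone. It sets out from 14, obtained by stopping step 10 before the LiOH stage and isolating the ester. Ring-closing metathesis of this conformationally free diene (second-generation Hoveyda–Grubbs catalyst, toluene, high dilution) should give the macrocyclic hydroxy ester F1. Saponification with LiOH gives the macrocyclic hydroxy acid F2. Transannular Mitsunobu lactonisation (PPh3, DIAD) with inversion at C6 comes back to the route at 17.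

Step 5 (cross-metathesis). The α-branched acrylate may fail to enter the catalytic cycle, so that only the diene homodimerises, or the E/Z control may be poor. The fallback builds the enoate without metathesis and sets out from 4. Deprotonation with n-BuLi and alkylation with 3-methylbut-3-en-1-yl trifluoromethanesulfonate gives the internal alkyne F3. PdCl2(PPh3)2-catalysed syn-hydrostannation with Bu3SnH, with tin going to the carbon next to the dioxolane, gives the vinylstannane F4. Iododestannylation with I2 gives the vinyl iodide F5 with retention. Alkoxycarbonylation (PdCl2(PPh3)2, CO, Me3SiCH2CH2OH, Et3N, DMF) then places the ester cis to the vinylic hydrogen and comes back to the route at 7.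

Step 10 (Barbier allylation). The facial selectivity with respect to the C8 stereocentre may be poor or reversed, and the syn selectivity may erode with the small aldehyde. The fallback replaces the equilibrating allylindium by a configurationally defined allylboronate and sets out from 12. Borylation with B2pin2 catalysed by Pd2(dba)3 gives the primary allylboronate F6, with CH2B cis to C8. Acid-catalysed allylboration of 13 (Sc(OTf)3, or a chiral BINOL-derived phosphoric acid to override the substrate bias) passes through a closed chair and should give the syn adduct. It comes back to the route at 14, which is saponified as in step 10.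

**Further compounds**

F1 | step 12 | macrocyclic (6S,7S,8S,9S) hydroxy methyl ester (ten-membered ring closed, lactone open) | COC(=O)C(=C)[C@H]1[C@@H](O)/C=C(/C)CC/C=C(/C(=O)OCC[Si](C)(C)C)[C@@H]2OC(C)(C)O[C@@H]12
F2 | step 12 | macrocyclic (6S,7S,8S,9S) hydroxy acid | OC(=O)C(=C)[C@H]1[C@@H](O)/C=C(/C)CC/C=C(/C(=O)OCC[Si](C)(C)C)[C@@H]2OC(C)(C)O[C@@H]12
F3 | step 5 | tert-butyl{[(4S,5S)-2,2-dimethyl-5-(5-methylhex-5-en-1-yn-1-yl)-1,3-dioxolan-4-yl]methoxy}dimethylsilane | C=C(C)CCC#C[C@@H]1OC(C)(C)O[C@H]1CO[Si](C)(C)C(C)(C)C
F4 | step 5 | vinylstannane (Bu3Sn on C10, syn to the vinylic hydrogen on C1) | C=C(C)CC/C=C(/[Sn](CCCC)(CCCC)CCCC)[C@@H]1OC(C)(C)O[C@H]1CO[Si](C)(C)C(C)(C)C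
F5 | step 5 | vinyl iodide (iodine on C10) | C=C(C)CC/C=C(/I)[C@@H]1OC(C)(C)O[C@H]1CO[Si](C)(C)C(C)(C)C
F6 | step 10 | pinacol allylboronate corresponding to 12 (CH2Bpin cis to C8) | C=C(C)CC/C=C(/C(=O)OCC[Si](C)(C)C)[C@@H]1OC(C)(C)O[C@H]1/C=C(\CB2OC(C)(C)C(C)(C)O2)C(=O)OC
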